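**Compound numbers used throughout**

1 (−)-camphene · 2 primary ozonide of 1 · 3 camphenilone · 4 4-methylpent-1-yne · 5 lithium acetylide of 4 · 6 propargylic alcohol · 7 allenol · 8 E-enone · 9 phloroglucinol · 10 carbinol adduct · 11 ortho-quinone methide (1-oxatriene) · 12 spiro 2H-chromene · 13 spiro chroman · 14 bis(iminium) salt · 15 target.

Locants: chroman numbering O1, C2 (spiro), C3, C4, C4a, C5–C8, C8a. Norbornane atoms are primed: C2' = C2, C3' = CMe2, C1' and C4' are the bridgeheads, C7' is the one-carbon bridge.

## Analysis of the target

Target 15 is a spiro compound in which a chroman (benzene ring A fused to pyran ring B) shares its C2 with C2' of a 3',3'-dimethylnorbornane. Ring A is a fully substituted phloroglucinol: O1 is the ring ether, C5 and C7 carry free hydroxyls, C6 and C8 carry formyl groups, and the benzylic C4 bears an isobutyl group. There are four stereocentres. The bridgeheads C1' and C4' are locked to each other by the bicycle. At the spiro carbon C2, O1 is endo and C3 is exo on the norbornane. At C4 the isobutyl group lies on the face of ring B that carries C3' (CMe2), so H4 is on the face of C1'. In these locants the configuration is 2R,4S,1'R,4'S. The aldehydes are reducible and must come after any hydrogenation. The tertiary alkyl aryl ether C2–O1 is the most delicate bond: heterolysis gives a tertiary norbornyl cation next to a quaternary carbon, which is open to Wagner–Meerwein shifts, and the diformylated phenoxide is a good leaving group. The main difficulty is that C2 is fully substituted and flanked by CMe2 and a bridgehead, so O1–C2 cannot be made with confidence by substitution or oxa-Michael addition, and its configuration must be related to C4 across ring B. The strategy rests on one feature: ring B joins a threefold-symmetric phloroglucinol, through O1 and C4a, to a three-carbon unit C4–C3–C2 in which C2 is the norbornane carbon. That is the pattern of an enone with carbonyl carbon C4 and a fully substituted beta carbon C2, and the norbornane with its CMe2 group and both bridgeheads is the skeleton of camphene less its methylene carbon.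

## Retrosynthetic reasoning

**15 to 13.** The two aryl–CHO bonds at C6 and C8 are cut first. The aldehydes would not survive the reduction that sets C4, and C6 and C8 are the only free positions of an arene activated by three oxygen donors. The forward step is a twofold electrophilic formylation of the free dihydroxyarene of 13, which keeps the end of the route free of protecting groups. It has to reach the diformyl stage without ionising C2–O1.

**13 to 12.** The hydrogens at C3 and C4 are removed to give the C3=C4 alkene of 12. This turns the C4 stereocentre into a question of facial selectivity governed by the spiro centre next to the alkene. The forward hydrogenation must deliver both hydrogens to the face of ring B that carries C1', away from CMe2.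

**12 to 8 and 9.** Both bonds that tie the three-carbon unit to the arene are cut: C4–C4a and O1–C2. Cutting here, and not at C2–C3 or O1–C8a, leaves the arene as the symmetric, unprotected 9 and the rest as enone 8. It also lets the hindered O1–C2 bond form by a pericyclic ring closure, not by a polar attack on a neopentyl-type carbon. The forward reaction must add a ring carbon of 9 to the carbonyl carbon of 8 (not to the beta carbon), dehydrate adduct 10 to oxatriene 11, close it to 12, and deliver the spiro epimer with O1 endo.

**8 to 6.** The enone is traced back by a 1,3-transposition of oxygen to the tertiary propargylic alcohol 6. No skeletal bond is cut. Direct carbonyl olefination of the hindered ketone 3 with a stabilised phosphorus reagent is not credible, whereas 6 is easily made and cannot eliminate along the Rupe pathway. The forward Meyer–Schuster rearrangement must avoid a free cation at C2' and give the E alkene.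

**6 to 3 and 4.** The C2'–alkyne bond is cut, giving ketone 3 and the terminal alkyne 4, which supplies C3, C4 and the isobutyl group in one piece. The forward step is an acetylide addition to a ketone that cannot enolise.

**3 to 1.** The carbonyl of 3 is traced to the exocyclic alkene of terpene 1, which supplies the CMe2 group and both bridgeheads in the required absolute configuration. The forward step is an oxidative cleavage of a 1,1-disubstituted alkene.

## Alternatives that were turned down

**Alternative 1:** The norbornane bonds C2–C1' and C3'–C4' are cut. This gives cyclopenta-1,3-diene A3 and the exocyclic enol ether A2, a 2-isopropylidene chroman that already carries C4.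
- Forward key step: one-electron oxidation of A2 to its cation radical and [4+2] addition of A3 across the tetrasubstituted C2=CMe2 bond, giving norbornene A1 with C2, C1' and C4' formed at once.
- For: two C–C bonds and three stereocentres arise in one step. C4 is in place beforehand, so no late facial hydrogenation is needed. The endo rule could place oxygen endo kinetically, so on the spiro configuration this route is at least as strong as the chosen one.
- Against: the dienophile is tetrasubstituted, its trialkoxyarene competes for the oxidant, and A3 oligomerises under such conditions. The only stereochemical information is C4, which is 1,3 to the reacting alkene, so the face of attack (and with it the absolute configuration of both bridgeheads) is poorly controlled. C4 needs its own asymmetric synthesis. The endgame adds an alkene hydrogenation, cleavage of two aryl methyl ethers under Lewis-acidic conditions that threaten C2–O1, and the formylation.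
- Comparison: the sequence is estimated at nine or more steps. The chosen route instead takes the bicycle from a terpene with the bridgeheads fixed and uses no protecting groups.

**Alternative 2:** O1–C8a and C4–C4a are cut. Ring A comes from the silyl aryl triflate A6, and the C2–C3–C4 unit with the spiro centre comes from hydroxy ester A5, an acetate aldol adduct of ketone 3.
- Forward key step: fluoride releases the 3,5-dimethoxyaryne. The tertiary alkoxide of A5 adds to the aryne carbon remote from the methoxy group (O1–C8a), and the aryl anion closes onto the ester (C4–C4a) to give chromanone A4.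
- For: the spiro centre is set earlier by kinetic exo addition of an enolate to 3, with no equilibration. On that point the route is stronger than the chosen one. The aryne regiochemistry is inherently correct.
- Against: the alkoxide of a tertiary beta-hydroxy ester of a hindered ketone is prone to retro-aldol cleavage under the basic fluoride conditions, and it is a poor aryne nucleophile. A4 lacks the isobutyl group, so an organometallic addition to a hindered, electron-rich, enolisable carbonyl, a dehydration and the same face-selective hydrogenation follow. Nothing is saved at C4. Two methyl ethers must then be cleaved under conditions hostile to C2–O1 before formylation.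
- Comparison: about ten steps against six. The chosen route offers brevity and free phenols throughout, at the price of thermodynamic, not kinetic, control of the spiro centre.

**Alternative 3:** C2–C3 and O1–C8a are cut. The fragments are ketone 3 and the primary Grignard reagent A8, which carries the C4 stereocentre and a 2,4,6-trifluorophenyl ring.
- Forward key step: lanthanide-salt-assisted addition of A8 to the exo face of 3 forms C2–C3 with oxygen endo. The tertiary alkoxide, after treatment with a strong amide base and warming, displaces an ortho fluoride (O1–C8a) to give A7.
- For: C2 and C4 are set independently and kinetically, by exo attack and a preformed centre. No equilibration and no facial hydrogenation are needed, so this is the strongest of the four on stereocontrol.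
- Against: A8 needs an enantioselective synthesis of several steps. The ring closure asks a hindered tertiary alkoxide to attack a ring activated only by fluorine. After A7, the two remaining fluorides must be exchanged for oxygen on a ring made electron-rich by O1, which means two forcing substitutions and a deprotection before formylation.
- Comparison: this is the longest route. The chosen route trades kinetic certainty for a six-step sequence in which the oxygenation pattern is present from the start.

Key step: step 4

Assumption: commercial (−)-camphene 1 is taken to be the (1S,4R) enantiomer of high optical purity. Every later compound inherits its enantiomeric purity; if the terpene is only enriched, upgrading by crystallisation would be attempted at the first crystalline intermediate.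

## Route

Step 1
Reactants: 1 (−)-camphene
Product: 3 camphenilone (3,3-dimethylnorbornan-2-one with the bridgeheads of 1), via primary ozonide 2 (not isolated)
Conditions: O3, CH2Cl2/MeOH, −78 °C; then Me2S, −78 °C → rt
Reagents that add atoms: ozone, `[O-][O+]=O`
Why: Ozonolysis of a 1,1-disubstituted alkene (1,3-dipolar cycloaddition to 2, cycloreversion, reductive work-up); either mode of fragmentation converges on the ketone. Neither bridgehead is touched, and 3 cannot enolise (C1' is a bridgehead, C3' is quaternary), so no stereocentre is at risk.

Step 2
Reactants: 3 camphenilone; 4 4-methylpent-1-yne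
Product: 6 3,3-dimethyl-2-(4-methylpent-1-yn-1-yl)norbornan-2-ol (hydroxyl endo), via lithium 4-methylpent-1-yn-1-ide 5 (not isolated)
Conditions: 4, n-BuLi, THF, −78 °C; then 3, −78 → 0 °C; aq NH4Cl
Reagents that add atoms: none
Why: 1,2-Addition of a lithium acetylide to a ketone that cannot enolise; the slim nucleophile tolerates the neopentyl-type carbonyl. Exo attack is expected, but this carbinol configuration is erased in step 3, so either epimer serves.

Step 3
Reactants: 6 3,3-dimethyl-2-(4-methylpent-1-yn-1-yl)norbornan-2-ol
Product: 8 (E)-1-(3,3-dimethylnorbornan-2-ylidene)-4-methylpentan-2-one, via allenol 7 (not isolated)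
Conditions: Ph3PAuNTf2 (2 mol%), MeOH (1 equiv), PhMe, rt → 50 °C
Reagents that add atoms: none
Why: Gold-catalysed Meyer–Schuster rearrangement (formal 1,3-hydroxyl shift to allenol 7, then tautomerisation). The Rupe pathway is closed because the carbinol carbon has no eliminable neighbouring hydrogen (C3' is quaternary, C1' is a bridgehead). The E isomer, with the acyl group turned away from CMe2, should be favoured by allylic strain and reached by equilibration under the reaction conditions.

Step 4
Reactants: 8 (E)-1-(3,3-dimethylnorbornan-2-ylidene)-4-methylpentan-2-one; 9 phloroglucinol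
Product: 12 5,7-dihydroxy-4-isobutyl spiro[2H-chromene-2,2'-(3,3-dimethylnorbornane)] (O1 endo), via carbinol adduct 10 (not isolated), via ortho-quinone methide 11 (not isolated)
Conditions: 9 (2.5 equiv), ethylenediammonium diacetate (EDDA, 30 mol%), PhMe/1,4-dioxane 4:1, 4 Å MS, 110 °C, slow addition of 8; heating continued until the spiro-epimer ratio no longer changes
Reagents that add atoms: none
Why: Proposed new method: the primary ammonium of EDDA should convert the ketone of 8 into a conjugated ketiminium, and because the beta carbon C2 is fully substituted and flanked by CMe2 and a bridgehead, the nucleophilic ring carbon of 9 should attack the carbonyl-derived carbon (C4–C4a) to give carbinol 10 or its amine counterpart; the closest known reaction type is the amine-salt-promoted formal [3+3] annulation of phenols with alpha,beta-unsaturated aldehydes to 2H-chromenes, and acid condensations of phenols with beta,beta-dialkyl enones show the same connectivity (aryl carbon on the carbonyl carbon, oxygen on the beta carbon). Loss of water from 10 gives the ortho-quinone methide 11, a 1-oxatriene in which the E geometry of 8 leaves only the bridgehead C–H on the inside. Ring B, the only ring formed, closes by thermal disrotatory oxa-6π electrocyclisation (O1–C2), driven by rearomatisation, so no substitution or conjugate addition at the hindered C2 is needed. The single new stereocentre, spiro C2, is to be set under thermodynamic control: ring opening back to 11 (thermal, or by acid-assisted C2–O1 heterolysis) should be possible at 110 °C, and the epimer with the small oxygen in the crowded endo position and the C3 methine exo should predominate, whereas kinetic closure from the exo face would favour the other epimer. Its absolute sense follows from the bridgeheads of 8. The step needs 1,2- over 1,4-selectivity (secured by the blocked beta carbon) and monoannulation (excess of 9, slow addition of 8), and the threefold symmetry of 9 removes any regiochemical choice on the arene.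

Step 5
Reactants: 12 5,7-dihydroxy-4-isobutyl spiro[2H-chromene-2,2'-(3,3-dimethylnorbornane)]
Product: 13 5,7-dihydroxy-4-isobutyl spiro[chroman-2,2'-(3,3-dimethylnorbornane)] (O1 endo; isobutyl cis to CMe2)
Conditions: H2 (4 bar), PtO2, EtOAc, rt
Reagents that add atoms: none
Why: Heterogeneous catalytic hydrogenation, syn addition to the styrene-type C3=C4 bond. On the CMe2 face the exo methyl of C3' is eclipsed with C3 and sits over the alkene, whereas the C1' face offers only the bridgehead hydrogen, so both hydrogens should arrive from the C1' face; this puts H4 cis to C1' and the isobutyl group cis to CMe2, as in the target. PtO2 is preferred to palladium to limit double-bond migration and allylic C–O hydrogenolysis.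

Step 6
Reactants: 13 5,7-dihydroxy-4-isobutyl spiro[chroman-2,2'-(3,3-dimethylnorbornane)]
Product: 15 5,7-dihydroxy-4-isobutyl spiro[chroman-2,2'-(3,3-dimethylnorbornane)]-6,8-dicarbaldehyde (the target), via bis(iminium) salt 14 (not isolated)
Conditions: POCl3 (5 equiv), DMF (8 equiv), MeCN, 0 → 40 °C; then aq NaOAc, rt → 50 °C
Reagents that add atoms: N,N-dimethylformamide, `CN(C)C=O` (the two formyl carbons); water, `O` (the two aldehyde oxygens)
Why: Twofold Vilsmeier–Haack formylation; C6 and C8 are the only free ring positions and each is ortho or para to three oxygen donors, as in the double formylation of phloroglucinol itself. Buffered hydrolysis of 14 keeps strong acid away from C2–O1, and no stereocentre is formed or touched.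

## Compound list

1 | (−)-camphene, (1S,4R)-2,2-dimethyl-3-methylidenebicyclo[2.2.1]heptane | `C=C2[C@@H]1CC[C@@H](C1)C2(C)C` | starting material
2 | primary ozonide of 1 (spiro 1,2,3-trioxolane at C2', either face) | `C1OOOC12[C@@H]3CC[C@@H](C3)C2(C)C` | intermediate
3 | camphenilone, (1R,4S)-3,3-dimethylbicyclo[2.2.1]heptan-2-one | `O=C2[C@@H]1CC[C@@H](C1)C2(C)C` | intermediate
4 | 4-methylpent-1-yne | `C#CCC(C)C` | starting material
5 | lithium 4-methylpent-1-yn-1-ide | `[Li]C#CCC(C)C` | intermediate
6 | 3,3-dimethyl-2-(4-methylpent-1-yn-1-yl)norbornan-2-ol, hydroxyl endo, bridgeheads as in 1 | `CC(C)CC#C[C@@]2(O)[C@@H]1CC[C@@H](C1)C2(C)C` | intermediate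
7 | 1-(3,3-dimethylnorbornan-2-ylidene)-4-methylpent-1-en-2-ol (allenol) | `CC(C)CC(O)=C=C2[C@@H]1CC[C@@H](C1)C2(C)C` | intermediate
8 | (E)-1-(3,3-dimethylnorbornan-2-ylidene)-4-methylpentan-2-one, acyl group cis to bridgehead C1' | `CC(C)CC(=O)/C=C2\[C@@H]1CC[C@@H](C1)C2(C)C` | intermediate
9 | phloroglucinol (benzene-1,3,5-triol) | `Oc1cc(O)cc(O)c1` | starting material
10 | 2-[(E)-1-(3,3-dimethylnorbornan-2-ylidene)-2-hydroxy-4-methylpentan-2-yl]benzene-1,3,5-triol, carbinol carbon unassigned | `CC(C)CC(O)(/C=C2\[C@@H]1CC[C@@H](C1)C2(C)C)c1c(O)cc(O)cc1O` | intermediate
11 | 6-[1-(3,3-dimethylnorbornan-2-ylidene)-4-methylpent-2-ylidene]-3,5-dihydroxycyclohexa-2,4-dien-1-one (ortho-quinone methide, 1-oxatriene) | `CC(C)CC(/C=C3\[C@@H]2CC[C@@H](C2)C3(C)C)=C1C(=O)C=C(O)C=C1O` | intermediate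
12 | 5,7-dihydroxy-4-isobutyl spiro[2H-chromene-2,2'-(3,3-dimethylnorbornane)], O1 endo and C3 exo on the norbornane | `CC(C)CC1=C[C@@]2(Oc3cc(O)cc(O)c31)[C@@H]1CC[C@@H](C1)C2(C)C` | intermediate
13 | 5,7-dihydroxy-4-isobutyl spiro[chroman-2,2'-(3,3-dimethylnorbornane)], O1 endo, isobutyl cis to CMe2 | `CC(C)C[C@H]1C[C@@]2(Oc3cc(O)cc(O)c31)[C@@H]1CC[C@@H](C1)C2(C)C` | intermediate
14 | 6,8-bis(dimethyliminiomethyl) derivative of 13, dichloride | `CC(C)C[C@H]1C[C@@]2(Oc3c(C=[N+](C)C)c(O)c(C=[N+](C)C)c(O)c31)[C@@H]1CC[C@@H](C1)C2(C)C.[Cl-].[Cl-]` | intermediate
15 | (2R,4S,1'R,4'S)-5,7-dihydroxy-4-isobutyl spiro[chroman-2,2'-(3,3-dimethylnorbornane)]-6,8-dicarbaldehyde | `CC(C)C[C@H]1C[C@@]2(Oc3c(C=O)c(O)c(C=O)c(O)c31)[C@@H]1CC[C@@H](C1)C2(C)C` | target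

## Step count and risk

Total step count: 6. Longest linear sequence: 6 steps (1 to 15); 4 and 9 are commercial and enter directly.

**Step 4 (key step, proposed new method).**
- What may go wrong: the arene may add too slowly to a ketone (as opposed to an aldehyde) carbonyl; a second molecule of 9 may capture 11 at C4 in competition with ring closure; and closure from the exo face may be followed by incomplete equilibration, leaving the spiro epimers as a mixture. Epimers would be separated and the minor one reheated under the reaction conditions.
- Fallback (known chemistry; sets out from 9 and 8, returns at 12): 9 would be converted with chloromethyl methyl ether and NaH in DMF into 1,3,5-tris(methoxymethoxy)benzene F1. This is lithiated between two ether groups (n-BuLi, THF, 0 °C) to [2,4,6-tris(methoxymethoxy)phenyl]lithium F2. After transmetalation with CeCl3, F2 adds 1,2 to the ketone of 8 at −78 °C, the beta carbon being blocked, to give the tertiary alcohol F3. HCl in MeOH at 40–50 °C removes the three acetal groups from F3 and ionises the doubly activated carbinol. The ortho-quinone methide 11 formed in this way closes to 12, and the same thermal equilibration of the spiro centre applies. Only the way C4–C4a is made is changed.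

**Step 3.**
- What may go wrong: the tertiary propargylic alcohol may ionise under the Lewis-acidic gold conditions to a norbornyl cation that undergoes skeletal Wagner–Meerwein shift, or the alkyne may be hydrated without transposition.
- Fallback (sets out from 3, returns at 8): ethoxyacetylene is lithiated (n-BuLi, THF, −78 °C) to lithium ethoxyacetylide F4, which adds to 3 to give 2-(ethoxyethynyl)-3,3-dimethylnorbornan-2-ol F5. The strongly polarised ynol ether rearranges under very mild acid (Sc(OTf)3 cat., CH2Cl2/EtOH, rt) without a free cation at C2', giving ethyl (E)-(3,3-dimethylnorbornan-2-ylidene)acetate F6. MeNH(OMe)·HCl with i-PrMgCl converts this into the N-methoxy-N-methylamide F7, and isobutylmagnesium bromide (THF, 0 °C) then gives 8.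

**Step 5.**
- What may go wrong: facial selectivity may be poor, the double bond may migrate on the metal surface into the isobutyl chain before reduction (which would erase the facial bias), and the hindered alkene may react slowly.
- Fallback (sets out from 12, returns at 13): the phenols are acetylated (Ac2O, pyridine, DMAP) to the diacetate of the chromene F8. F8 is reduced homogeneously with a cationic iridium catalyst bearing a chiral phosphine–oxazoline ligand, [Ir(cod)(tBu-PHOX)]BArF (H2 50 bar, CH2Cl2). The ligand enantiomer is chosen to add on the C1' face, so that catalyst control reinforces the substrate bias and no surface isomerisation can occur. This gives the diacetate of the chroman F9, and K2CO3 in MeOH returns 13.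

**Step 6.**
- What may go wrong: the reaction may stop after the first formylation because the ring is deactivated, the phenols may be O-formylated, and the C2–O1 bond may undergo acid-promoted heterolysis once the arene is electron-poor, during iminium hydrolysis.
- Fallback (sets out from 13, returns at 15): protection with NaH and chloromethyl methyl ether gives the bis(methoxymethyl) ether F10. NBS (2 equiv, MeCN, 0 °C) fills the two free positions to give the 6,8-dibromide F11. Double bromine–lithium exchange (t-BuLi, 4.2 equiv, THF, −78 °C) gives the 6,8-dilithio compound F12, each lithium flanked by two oxygens, and quenching with DMF gives the bis(methoxymethyl) ether of the dialdehyde F13. Dilute HCl in MeOH/THF at rt removes both acetals, each made labile by its ortho formyl group, and gives 15.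

## Further compounds

F1 | step 4 | 1,3,5-tris(methoxymethoxy)benzene | `COCOc1cc(OCOC)cc(OCOC)c1`
F2 | step 4 | [2,4,6-tris(methoxymethoxy)phenyl]lithium | `[Li]c1c(OCOC)cc(OCOC)cc1OCOC`
F3 | step 4 | (E)-1-(3,3-dimethylnorbornan-2-ylidene)-4-methyl-2-[2,4,6-tris(methoxymethoxy)phenyl]pentan-2-ol | `CC(C)CC(O)(/C=C2\[C@@H]1CC[C@@H](C1)C2(C)C)c1c(OCOC)cc(OCOC)cc1OCOC`
F4 | step 3 | lithium ethoxyacetylide | `[Li]C#COCC`
F5 | step 3 | 2-(ethoxyethynyl)-3,3-dimethylnorbornan-2-ol, hydroxyl endo | `CCOC#C[C@@]2(O)[C@@H]1CC[C@@H](C1)C2(C)C`
F6 | step 3 | ethyl (E)-(3,3-dimethylnorbornan-2-ylidene)acetate | `CCOC(=O)/C=C2\[C@@H]1CC[C@@H](C1)C2(C)C`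
F7 | step 3 | (E)-2-(3,3-dimethylnorbornan-2-ylidene)-N-methoxy-N-methylacetamide | `CON(C)C(=O)/C=C2\[C@@H]1CC[C@@H](C1)C2(C)C`
F8 | step 5 | 5,7-diacetoxy-4-isobutyl spiro[2H-chromene-2,2'-(3,3-dimethylnorbornane)] | `CC(C)CC1=C[C@@]2(Oc3cc(OC(C)=O)cc(OC(C)=O)c31)[C@@H]1CC[C@@H](C1)C2(C)C`
F9 | step 5 | 5,7-diacetoxy-4-isobutyl spiro[chroman-2,2'-(3,3-dimethylnorbornane)] | `CC(C)C[C@H]1C[C@@]2(Oc3cc(OC(C)=O)cc(OC(C)=O)c31)[C@@H]1CC[C@@H](C1)C2(C)C`
F10 | step 6 | 4-isobutyl-5,7-bis(methoxymethoxy) spiro[chroman-2,2'-(3,3-dimethylnorbornane)] | `CC(C)C[C@H]1C[C@@]2(Oc3cc(OCOC)cc(OCOC)c31)[C@@H]1CC[C@@H](C1)C2(C)C`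
F11 | step 6 | 6,8-dibromo-4-isobutyl-5,7-bis(methoxymethoxy) spiro[chroman-2,2'-(3,3-dimethylnorbornane)] | `CC(C)C[C@H]1C[C@@]2(Oc3c(Br)c(OCOC)c(Br)c(OCOC)c31)[C@@H]1CC[C@@H](C1)C2(C)C`
F12 | step 6 | 6,8-dilithio-4-isobutyl-5,7-bis(methoxymethoxy) spiro[chroman-2,2'-(3,3-dimethylnorbornane)] | `CC(C)C[C@H]1C[C@@]2(Oc3c([Li])c(OCOC)c([Li])c(OCOC)c31)[C@@H]1CC[C@@H](C1)C2(C)C`
F13 | step 6 | 4-isobutyl-5,7-bis(methoxymethoxy) spiro[chroman-2,2'-(3,3-dimethylnorbornane)]-6,8-dicarbaldehyde | `CC(C)C[C@H]1C[C@@]2(Oc3c(C=O)c(OCOC)c(C=O)c(OCOC)c31)[C@@H]1CC[C@@H](C1)C2(C)C`
A1 | alternative 1 | 4-isobutyl-5,7-dimethoxy spiro[chroman-2,2'-(3,3-dimethylnorborn-5-ene)] | `CC(C)C[C@H]1C[C@@]2(Oc3cc(OC)cc(OC)c31)[C@@H]1C=C[C@@H](C1)C2(C)C`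
A2 | alternative 1 | 4-isobutyl-5,7-dimethoxy-2-(propan-2-ylidene)chroman | `CC(C)C[C@H]1CC(=C(C)C)Oc2cc(OC)cc(OC)c21`
A3 | alternative 1 | cyclopenta-1,3-diene | `C1=CCC=C1`
A4 | alternative 2 | 5,7-dimethoxy spiro[chroman-2,2'-(3,3-dimethylnorbornan)]-4-one | `O=C1C[C@@]2(Oc3cc(OC)cc(OC)c31)[C@@H]1CC[C@@H](C1)C2(C)C`
A5 | alternative 2 | methyl 2-(2-hydroxy-3,3-dimethylnorbornan-2-yl)acetate, hydroxyl endo | `COC(=O)C[C@@]2(O)[C@@H]1CC[C@@H](C1)C2(C)C`
A6 | alternative 2 | 3,5-dimethoxy-2-(trimethylsilyl)phenyl trifluoromethanesulfonate | `COc1cc(OC)c([Si](C)(C)C)c(OS(=O)(=O)C(F)(F)F)c1`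
A7 | alternative 3 | 5,7-difluoro-4-isobutyl spiro[chroman-2,2'-(3,3-dimethylnorbornane)] | `CC(C)C[C@H]1C[C@@]2(Oc3cc(F)cc(F)c31)[C@@H]1CC[C@@H](C1)C2(C)C`
A8 | alternative 3 | [4-methyl-2-(2,4,6-trifluorophenyl)pentyl]magnesium bromide | `CC(C)C[C@@H](C[Mg]Br)c1c(F)cc(F)cc1F`
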